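**Plan**

Numbering: ring C1–C6 of the methylhydroquinone with the side chain on C6; chain C1' (benzylic CH2) to C15' (tertiary carbinol).
- Retrosynthesis: cut C12'–C13' (aldehyde plus E-alkenyl iodide), then C1'–C2' together with C3'–CH3 (one pot), then C4'–C5' (propargylation of a geranyl-derived enal); the hydroquinone travels as its dimethyl ether.
- Enabling feature: C2'=C3' is an E-trisubstituted alkene whose C2' carries only H and the benzylic C1' (bound to ring C6), and whose C3' carries CH3 and C4'H2–C5'H(O). This is the pattern left by syn addition of CH3–metal to the terminal alkyne C2'≡C3' of a homopropargylic alcohol, followed by benzylation at the metal-bearing C2'.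
- Forward: geranyl acetate gives the C5'–C12' enal; propargylation adds C2'–C4'; the one-pot methylalumination/benzylation adds C3'–CH3 and the arene (from 2-hydroxy-3-methylbenzoic acid); a Nozaki–Hiyama–Kishi coupling adds C13'–C15'. No ring is formed; the benzene ring comes with the starting material.
- Stereochemistry: C11' (S) from hydroxyl-directed Ru–BINAP hydrogenation; C5' (S) from chiral phosphoric acid catalysed propargylboration; 6'E from geranyl acetate, 2'E from syn-carbometalation, 13'E from syn-hydrostannylation.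

Key step: step 11

Assumption: the face selection of Ru(OAc)2[(S)-BINAP] on the 2-methyl allylic alcohol 2 is taken to follow that known for geraniol, and that of the (S)-phosphoric acid on enal 6 to follow that known for aryl and alkenyl aldehydes; the (S)-ligand and (S)-acid are specified on this basis.

**Route**

Step 1
Reactants: 1 geranyl acetate
Product: 2 (2E,6E)-8-hydroxy-3,7-dimethylocta-2,6-dien-1-yl acetate
Conditions: SeO2 (0.1 equiv), t-BuOOH (70% aq., 3 equiv), salicylic acid (0.1 equiv), CH2Cl2, 20 °C
Reagents that add atoms: tert-butyl hydroperoxide, CC(C)(C)OO (terminal oxidant; the oxygen is passed on by selenium dioxide, O=[Se]=O)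
Why: Selenium dioxide allylic oxidation (ene reaction then [2,3]-sigmatropic shift) should attack the E-methyl group of the electron-rich terminal trisubstituted alkene, while the alkene carrying the allylic acetate is deactivated and stays untouched.

Step 2
Reactants: 2 (2E,6E)-8-hydroxy-3,7-dimethylocta-2,6-dien-1-yl acetate
Product: 3 (2E,7S)-8-hydroxy-3,7-dimethyloct-2-en-1-yl acetate
Conditions: H2 (100 atm), Ru(OAc)2[(S)-BINAP] (1 mol%), MeOH, 25 °C
Reagents that add atoms: none
Why: Noyori hydroxyl-directed asymmetric hydrogenation should reduce only the alkene with a free allylic OH (the acetate-bearing alkene cannot bind ruthenium through an alkoxide), and hydrogen delivery to the same face of the allylic alcohol plane as in geraniol should set C7 as S.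

Step 3
Reactants: 3 (2E,7S)-8-hydroxy-3,7-dimethyloct-2-en-1-yl acetate
Product: 4 (2E,7S)-8-[(tert-butyldimethylsilyl)oxy]-3,7-dimethyloct-2-en-1-yl acetate
Conditions: TBSCl, imidazole, DMF, 20 °C
Reagents that add atoms: tert-butyldimethylsilyl chloride, CC(C)(C)[Si](C)(C)Cl
Why: Imidazole-promoted silylation of a primary alcohol is routine and leaves the allylic acetate alone.

Step 4
Reactants: 4 (2E,7S)-8-[(tert-butyldimethylsilyl)oxy]-3,7-dimethyloct-2-en-1-yl acetate
Product: 5 (2E,7S)-8-[(tert-butyldimethylsilyl)oxy]-3,7-dimethyloct-2-en-1-ol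
Conditions: K2CO3 (0.3 equiv), MeOH, 20 °C
Reagents that add atoms: none
Why: Base-catalysed transesterification (methanolysis) removes the acetate without affecting the silyl ether or the remote stereocentre.

Step 5
Reactants: 5 (2E,7S)-8-[(tert-butyldimethylsilyl)oxy]-3,7-dimethyloct-2-en-1-ol
Product: 6 (2E,7S)-8-[(tert-butyldimethylsilyl)oxy]-3,7-dimethyloct-2-enal
Conditions: MnO2 (activated, excess), CH2Cl2, 20 °C
Reagents that add atoms: none
Why: MnO2 oxidation is selective for allylic alcohols, should give the enal without E/Z isomerisation and cannot touch the silyl ether.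

Step 6
Reactants: 6 (2E,7S)-8-[(tert-butyldimethylsilyl)oxy]-3,7-dimethyloct-2-enal; 7 allenylboronic acid pinacol ester
Product: 8 (4S,5E,10S)-11-[(tert-butyldimethylsilyl)oxy]-6,10-dimethylundec-5-en-1-yn-4-ol
Conditions: (S)-3,3'-bis(2,4,6-triisopropylphenyl)-1,1'-binaphthyl-2,2'-diyl hydrogen phosphate (10 mol%), 4 Å molecular sieves, toluene, 0 °C; aq. NaHCO3 work-up
Reagents that add atoms: allenylboronic acid pinacol ester 7, C=C=CB1OC(C)(C)C(C)(C)O1
Why: In this chiral Brønsted acid catalysed propargylboration the acid activates the boronate, the allenyl group is delivered by 1,2-addition through a closed six-membered SE2' transition state so that only the homopropargylic alcohol forms, and the (S)-acid should direct attack to the aldehyde face that gives the 4S carbinol regardless of the remote C10 centre.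

Step 7
Reactants: 9 2-hydroxy-3-methylbenzoic acid
Product: 11 2,5-dihydroxy-3-methylbenzoic acid, via aryl sulfate 10 (not isolated)
Conditions: K2S2O8, aq. NaOH, 0 → 20 °C; then aq. HCl, 90 °C
Reagents that add atoms: potassium peroxodisulfate, [K+].[K+].[O-]S(=O)(=O)OOS(=O)(=O)[O-]
Why: In the Elbs persulfate oxidation the phenoxide is attacked by peroxodisulfate at the only open position para to the phenol oxygen (both ortho positions are blocked), and hot acid then hydrolyses the aryl sulfate.

Step 8
Reactants: 11 2,5-dihydroxy-3-methylbenzoic acid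
Product: 12 methyl 2,5-dimethoxy-3-methylbenzoate
Conditions: CH3I (excess), K2CO3, DMF, 50 °C
Reagents that add atoms: iodomethane, CI
Why: Williamson O-methylation should cap both phenols and the carboxylate in one operation.

Step 9
Reactants: 12 methyl 2,5-dimethoxy-3-methylbenzoate
Product: 13 (2,5-dimethoxy-3-methylphenyl)methanol
Conditions: LiAlH4, THF, 0 °C
Reagents that add atoms: none
Why: Hydride reduction of the ester gives the benzylic alcohol and leaves the aryl methyl ethers untouched.

Step 10
Reactants: 13 (2,5-dimethoxy-3-methylphenyl)methanol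
Product: 14 2,5-dimethoxy-3-methylbenzyl chloride
Conditions: SOCl2, CH2Cl2, 0 → 20 °C
Reagents that add atoms: thionyl chloride, O=S(Cl)Cl
Why: Chlorodehydroxylation through the chlorosulfite ester is standard for benzylic alcohols, and the low temperature keeps the electron-rich ring from being alkylated by the product.

Step 11
Reactants: 8 (4S,5E,10S)-11-[(tert-butyldimethylsilyl)oxy]-6,10-dimethylundec-5-en-1-yn-4-ol; 15 trimethylaluminium; 14 2,5-dimethoxy-3-methylbenzyl chloride
Product: 17 (2E,5S,6E,11S)-12-[(tert-butyldimethylsilyl)oxy]-1-(2,5-dimethoxy-3-methylphenyl)-3,7,11-trimethyldodeca-2,6-dien-5-ol, via alkenylalane 16 (not isolated)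
Conditions: Al(CH3)3 (3.5 equiv), Cp2ZrCl2 (0.25 equiv), CH2Cl2, 0 → 20 °C; excess Al(CH3)3 and solvent removed in vacuo at 20 °C; THF, 14 (1.2 equiv), zerovalent nickel from NiCl2(PPh3)2 (5 mol%) and n-BuLi (10 mol%), 0 → 20 °C; aq. KNaC4H4O6 (potassium sodium tartrate) work-up
Reagents that add atoms: trimethylaluminium 15, C[Al](C)C
Why: Al(CH3)3 first turns the hydroxyl into its dimethylaluminium alkoxide, and a methylzirconocene–aluminium species then adds CH3 and metal syn across the terminal alkyne through a four-centre transition state, CH3 to the internal carbon C3' and metal to C2', giving after exchange to aluminium the (E)-alkenylalane 16. Zerovalent nickel, made from NiCl2(PPh3)2 and n-BuLi, inserts into the benzylic C–Cl bond of 14, takes over the alkenyl group from aluminium with retention of geometry and forms C1'–C2' by reductive elimination. The closest known reaction type is the Negishi zirconium-catalysed methylalumination of terminal alkynes, homopropargylic alcohols included, followed by nickel-catalysed coupling of the alkenylalane with a benzylic chloride as practised for prenylated quinone side chains. No ring is closed and no stereocentre is created, so C5' and C11' pass through unchanged. The step needs terminal regioselectivity and syn addition (2'E): the unsubstituted alkyne terminus and the concerted addition provide them, and keeping the mixture at or below 20 °C should prevent the neighbouring aluminium alkoxide from chelating and isomerising the alkenylalane. Stripping excess Al(CH3)3 before the nickel is added limits methyl transfer to 14, and the C6'=C7' alkene and the silyl ether are inert to both metals.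

Step 12
Reactants: 17 (2E,5S,6E,11S)-12-[(tert-butyldimethylsilyl)oxy]-1-(2,5-dimethoxy-3-methylphenyl)-3,7,11-trimethyldodeca-2,6-dien-5-ol
Product: 18 (2E,5S,6E,11S)-12-[(tert-butyldimethylsilyl)oxy]-1-(2,5-dimethoxy-3-methylphenyl)-3,7,11-trimethyldodeca-2,6-dien-5-yl acetate
Conditions: Ac2O, pyridine, DMAP (cat.), CH2Cl2, 0 → 20 °C
Reagents that add atoms: acetic anhydride, CC(=O)OC(C)=O
Why: DMAP-catalysed acylation of the secondary allylic alcohol involves only the O–H bond, so the C5' configuration is retained.

Step 13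
Reactants: 18 (2E,5S,6E,11S)-12-[(tert-butyldimethylsilyl)oxy]-1-(2,5-dimethoxy-3-methylphenyl)-3,7,11-trimethyldodeca-2,6-dien-5-yl acetate
Product: 19 (2E,5S,6E,11S)-1-(2,5-dimethoxy-3-methylphenyl)-12-hydroxy-3,7,11-trimethyldodeca-2,6-dien-5-yl acetate
Conditions: HF·pyridine, pyridine, THF, 0 → 20 °C
Reagents that add atoms: none
Why: Buffered fluoride desilylation should cleave the primary silyl ether without ionising or transesterifying the allylic acetate.

Step 14
Reactants: 19 (2E,5S,6E,11S)-1-(2,5-dimethoxy-3-methylphenyl)-12-hydroxy-3,7,11-trimethyldodeca-2,6-dien-5-yl acetate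
Product: 20 (2E,5S,6E,11S)-1-(2,5-dimethoxy-3-methylphenyl)-3,7,11-trimethyl-12-oxododeca-2,6-dien-5-yl acetate
Conditions: Dess–Martin periodinane, NaHCO3, CH2Cl2, 0 → 20 °C; used without storage
Reagents that add atoms: none
Why: Dess–Martin oxidation under bicarbonate buffer should give the α-branched aldehyde without epimerising C11'.

Step 15
Reactants: 21 2-methylbut-3-yn-2-ol
Product: 22 (E)-2-methyl-4-(tributylstannyl)but-3-en-2-ol
Conditions: Bu3SnH, PdCl2(PPh3)2 (2 mol%), THF, 0 → 20 °C
Reagents that add atoms: tributyltin hydride, CCCC[SnH](CCCC)CCCC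
Why: Palladium-catalysed syn-hydrostannylation should place tin on the terminal carbon, away from the bulky tertiary carbinol, and so give the E-alkenylstannane.

Step 16
Reactants: 22 (E)-2-methyl-4-(tributylstannyl)but-3-en-2-ol
Product: 23 (E)-4-iodo-2-methylbut-3-en-2-ol
Conditions: I2, CH2Cl2, 0 °C
Reagents that add atoms: iodine, II
Why: Iododestannylation is an ipso electrophilic substitution that proceeds with retention of alkene geometry.

Step 17
Reactants: 20 (2E,5S,6E,11S)-1-(2,5-dimethoxy-3-methylphenyl)-3,7,11-trimethyl-12-oxododeca-2,6-dien-5-yl acetate; 23 (E)-4-iodo-2-methylbut-3-en-2-ol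
Product: 24 (2E,5S,6E,11S,12RS,13E)-1-(2,5-dimethoxy-3-methylphenyl)-12,15-dihydroxy-3,7,11,15-tetramethylhexadeca-2,6,13-trien-5-yl acetate (both C12 epimers)
Conditions: CrCl2 (6 equiv), NiCl2 (2 mol%), 23 (2.5 equiv), DMSO, 20 °C
Reagents that add atoms: none
Why: In the Nozaki–Hiyama–Kishi coupling the alkenylchromium species adds only to the aldehyde, tolerates the acetate and the free tertiary hydroxyl, and is not basic enough to epimerise C11'; the C12' configuration is irrelevant because that carbon is oxidised next.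

Step 18
Reactants: 24 (2E,5S,6E,11S,12RS,13E)-1-(2,5-dimethoxy-3-methylphenyl)-12,15-dihydroxy-3,7,11,15-tetramethylhexadeca-2,6,13-trien-5-yl acetate
Product: 25 (2E,5S,6E,11S,13E)-1-(2,5-dimethoxy-3-methylphenyl)-15-hydroxy-3,7,11,15-tetramethyl-12-oxohexadeca-2,6,13-trien-5-yl acetate
Conditions: Dess–Martin periodinane, NaHCO3, CH2Cl2, 0 °C
Reagents that add atoms: none
Why: Dess–Martin oxidation should convert both C12' epimers of the secondary allylic alcohol into the E-enone, while the tertiary alcohol cannot be oxidised and the buffer protects C11'.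

Step 19
Reactants: 25 (2E,5S,6E,11S,13E)-1-(2,5-dimethoxy-3-methylphenyl)-15-hydroxy-3,7,11,15-tetramethyl-12-oxohexadeca-2,6,13-trien-5-yl acetate
Product: 26 (2E,5S,6E,11S,13E)-15-hydroxy-3,7,11,15-tetramethyl-1-(5-methyl-3,6-dioxocyclohexa-1,4-dien-1-yl)-12-oxohexadeca-2,6,13-trien-5-yl acetate
Conditions: (NH4)2Ce(NO3)6 (2.5 equiv), CH3CN/H2O, 0 °C
Reagents that add atoms: water, O
Why: Oxidative demethylation of the para-dimethoxyarene by tetravalent cerium (two one-electron oxidations, water attacking the ring carbons and methanol leaving) should be faster at 0 °C than any oxidation of the isolated alkenes, the enone or the tertiary alcohol.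

Step 20
Reactants: 26 (2E,5S,6E,11S,13E)-15-hydroxy-3,7,11,15-tetramethyl-1-(5-methyl-3,6-dioxocyclohexa-1,4-dien-1-yl)-12-oxohexadeca-2,6,13-trien-5-yl acetate
Product: 27 (2E,5S,6E,11S,13E)-1-(2,5-dihydroxy-3-methylphenyl)-15-hydroxy-3,7,11,15-tetramethyl-12-oxohexadeca-2,6,13-trien-5-yl acetate (the target)
Conditions: aq. Na2S2O4, EtOAc, 20 °C, under argon
Reagents that add atoms: none
Why: Two-electron reduction of the quinone by dithionite under neutral two-phase conditions should release the hydroquinone and leave the enone and the acetate untouched.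

**Compound list**

1 | geranyl acetate | CC(=O)OC/C=C(\C)CCC=C(C)C | starting material
2 | (2E,6E)-8-hydroxy-3,7-dimethylocta-2,6-dien-1-yl acetate | CC(=O)OC/C=C(\C)CC/C=C(\C)CO | intermediate
3 | (2E,7S)-8-hydroxy-3,7-dimethyloct-2-en-1-yl acetate | CC(=O)OC/C=C(\C)CCC[C@H](C)CO | intermediate
4 | (2E,7S)-8-[(tert-butyldimethylsilyl)oxy]-3,7-dimethyloct-2-en-1-yl acetate | CC(=O)OC/C=C(\C)CCC[C@H](C)CO[Si](C)(C)C(C)(C)C | intermediate
5 | (2E,7S)-8-[(tert-butyldimethylsilyl)oxy]-3,7-dimethyloct-2-en-1-ol | OC/C=C(\C)CCC[C@H](C)CO[Si](C)(C)C(C)(C)C | intermediate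
6 | (2E,7S)-8-[(tert-butyldimethylsilyl)oxy]-3,7-dimethyloct-2-enal | O=C/C=C(\C)CCC[C@H](C)CO[Si](C)(C)C(C)(C)C | intermediate
7 | allenylboronic acid pinacol ester | C=C=CB1OC(C)(C)C(C)(C)O1 | starting material
8 | (4S,5E,10S)-11-[(tert-butyldimethylsilyl)oxy]-6,10-dimethylundec-5-en-1-yn-4-ol | O[C@H](/C=C(\C)CCC[C@H](C)CO[Si](C)(C)C(C)(C)C)CC#C | intermediate
9 | 2-hydroxy-3-methylbenzoic acid | Cc1cccc(C(=O)O)c1O | starting material
10 | 2-hydroxy-3-methyl-5-(sulfooxy)benzoic acid (aryl sulfate, present as its salt, not isolated) | Cc1cc(OS(=O)(=O)O)cc(C(=O)O)c1O | intermediate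
11 | 2,5-dihydroxy-3-methylbenzoic acid | Cc1cc(O)cc(C(=O)O)c1O | intermediate
12 | methyl 2,5-dimethoxy-3-methylbenzoate | COC(=O)c1cc(OC)cc(C)c1OC | intermediate
13 | (2,5-dimethoxy-3-methylphenyl)methanol | COc1cc(C)c(OC)c(CO)c1 | intermediate
14 | 2,5-dimethoxy-3-methylbenzyl chloride | COc1cc(C)c(OC)c(CCl)c1 | intermediate
15 | trimethylaluminium | C[Al](C)C | starting material
16 | (E)-alkenyldimethylalane of 8 carrying the C5' hydroxyl as its dimethylaluminium alkoxide (not isolated) | C[Al](C)O[C@H](/C=C(\C)CCC[C@H](C)CO[Si](C)(C)C(C)(C)C)C/C(C)=C/[Al](C)C | intermediate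
17 | (2E,5S,6E,11S)-12-[(tert-butyldimethylsilyl)oxy]-1-(2,5-dimethoxy-3-methylphenyl)-3,7,11-trimethyldodeca-2,6-dien-5-ol | O[C@H](/C=C(\C)CCC[C@H](C)CO[Si](C)(C)C(C)(C)C)C/C(C)=C/Cc1cc(OC)cc(C)c1OC | intermediate
18 | (2E,5S,6E,11S)-12-[(tert-butyldimethylsilyl)oxy]-1-(2,5-dimethoxy-3-methylphenyl)-3,7,11-trimethyldodeca-2,6-dien-5-yl acetate | CC(=O)O[C@H](/C=C(\C)CCC[C@H](C)CO[Si](C)(C)C(C)(C)C)C/C(C)=C/Cc1cc(OC)cc(C)c1OC | intermediate
19 | (2E,5S,6E,11S)-1-(2,5-dimethoxy-3-methylphenyl)-12-hydroxy-3,7,11-trimethyldodeca-2,6-dien-5-yl acetate | CC(=O)O[C@H](/C=C(\C)CCC[C@H](C)CO)C/C(C)=C/Cc1cc(OC)cc(C)c1OC | intermediate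
20 | (2E,5S,6E,11S)-1-(2,5-dimethoxy-3-methylphenyl)-3,7,11-trimethyl-12-oxododeca-2,6-dien-5-yl acetate | CC(=O)O[C@H](/C=C(\C)CCC[C@H](C)C=O)C/C(C)=C/Cc1cc(OC)cc(C)c1OC | intermediate
21 | 2-methylbut-3-yn-2-ol | CC(C)(O)C#C | starting material
22 | (E)-2-methyl-4-(tributylstannyl)but-3-en-2-ol | CC(C)(O)/C=C/[Sn](CCCC)(CCCC)CCCC | intermediate
23 | (E)-4-iodo-2-methylbut-3-en-2-ol | CC(C)(O)/C=C/I | intermediate
24 | (2E,5S,6E,11S,12RS,13E)-1-(2,5-dimethoxy-3-methylphenyl)-12,15-dihydroxy-3,7,11,15-tetramethylhexadeca-2,6,13-trien-5-yl acetate (both C12 epimers) | CC(=O)O[C@H](/C=C(\C)CCC[C@H](C)C(O)/C=C/C(C)(C)O)C/C(C)=C/Cc1cc(OC)cc(C)c1OC | intermediate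
25 | (2E,5S,6E,11S,13E)-1-(2,5-dimethoxy-3-methylphenyl)-15-hydroxy-3,7,11,15-tetramethyl-12-oxohexadeca-2,6,13-trien-5-yl acetate | CC(=O)O[C@H](/C=C(\C)CCC[C@H](C)C(=O)/C=C/C(C)(C)O)C/C(C)=C/Cc1cc(OC)cc(C)c1OC | intermediate
26 | (2E,5S,6E,11S,13E)-15-hydroxy-3,7,11,15-tetramethyl-1-(5-methyl-3,6-dioxocyclohexa-1,4-dien-1-yl)-12-oxohexadeca-2,6,13-trien-5-yl acetate | CC(=O)O[C@H](/C=C(\C)CCC[C@H](C)C(=O)/C=C/C(C)(C)O)C/C(C)=C/CC1=CC(=O)C=C(C)C1=O | intermediate
27 | (2E,5S,6E,11S,13E)-1-(2,5-dihydroxy-3-methylphenyl)-15-hydroxy-3,7,11,15-tetramethyl-12-oxohexadeca-2,6,13-trien-5-yl acetate | CC(=O)O[C@H](/C=C(\C)CCC[C@H](C)C(=O)/C=C/C(C)(C)O)C/C(C)=C/Cc1cc(O)cc(C)c1O | target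

**Totals and risks**

Total step count: 20. Longest linear sequence: 14 steps (steps 1–6, 11–14 and 17–20, from geranyl acetate); the arene branch (steps 7–10) and the alkenyl iodide branch (steps 15–16) are side branches.

Steps most likely to fail:

1. Step 11. The aluminium alkoxide next to the alkyne may slow the methylalumination and, by chelation, allow the alkenylalane to isomerise, eroding the 2'E geometry; methyl transfer from aluminium to the benzyl chloride at nickel may compete with alkenyl transfer. The fallback sets out from 8 and separates the two events. The alkenylalane 16 is generated as before but quenched with I2 in THF at −30 °C to give (1E,4S,5E,10S)-11-[(tert-butyldimethylsilyl)oxy]-1-iodo-2,6-dimethylundeca-1,5-dien-4-ol F1, which can be purified and checked for geometric purity. Separately, 14 is converted with zinc dust and LiCl in THF into (2,5-dimethoxy-3-methylbenzyl)zinc chloride F2. A Negishi cross-coupling of F1 with excess F2 (Pd(OAc)2, SPhos, THF, 20 °C) reverses the polarity of the C1'–C2' bond formation and returns to the route at 17.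

2. Step 2. Face discrimination by the ruthenium catalyst on a 2-methyl-substituted allylic alcohol may be insufficient or of the opposite sense, and alkene migration may compete with hydrogenation. The fallback sets out from 2 and moves the hydrogenation to the carboxylic acid level, where 2-methylalk-2-enoic acids are classic substrates for carboxylate-directed hydrogenation. MnO2 oxidation gives (2E,6E)-3,7-dimethyl-8-oxoocta-2,6-dien-1-yl acetate F3. Pinnick oxidation (NaClO2, NaH2PO4, 2-methylbut-2-ene, t-BuOH/H2O) gives (2E,6E)-8-acetoxy-2,6-dimethylocta-2,6-dienoic acid F4. Hydrogenation with H2 (4 atm) and Ru(OAc)2[(S)-BINAP] in MeOH should give (2S,6E)-8-acetoxy-2,6-dimethyloct-6-enoic acid F5. Activation with isobutyl chloroformate and N-methylmorpholine in THF at −15 °C gives the mixed anhydride (2S,6E)-8-acetoxy-2,6-dimethyloct-6-enoic isobutyl carbonic anhydride F6, and NaBH4 in aqueous THF reduces it chemoselectively, returning to the route at 3.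

3. Step 6. Facial selectivity of the phosphoric acid catalysed addition may be poor on a β,β-disubstituted enal, or the catalysed path may be slow enough for the uncatalysed background addition to compete. The fallback sets out from 6 and replaces catalyst control by resolution. A zinc-mediated Barbier propargylation (propargyl bromide, zinc dust, THF/aq. NH4Cl) should give (4RS,5E,10S)-11-[(tert-butyldimethylsilyl)oxy]-6,10-dimethylundec-5-en-1-yn-4-ol F7 as a mixture of C4 epimers. Lipase-catalysed acylation (Candida antarctica lipase B, vinyl acetate, tert-butyl methyl ether, 30 °C) should, by the empirical size rule for secondary alcohols, acetylate the 4R epimer to (4R,5E,10S)-11-[(tert-butyldimethylsilyl)oxy]-6,10-dimethylundec-5-en-1-yn-4-yl acetate F8. The unreacted 4S alcohol is separated by chromatography and rejoins the route at 8.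

**Further compounds**

F1 | step 11 | (1E,4S,5E,10S)-11-[(tert-butyldimethylsilyl)oxy]-1-iodo-2,6-dimethylundeca-1,5-dien-4-ol | O[C@H](/C=C(\C)CCC[C@H](C)CO[Si](C)(C)C(C)(C)C)C/C(C)=C/I
F2 | step 11 | (2,5-dimethoxy-3-methylbenzyl)zinc chloride | COc1cc(C)c(OC)c(C[Zn]Cl)c1
F3 | step 2 | (2E,6E)-3,7-dimethyl-8-oxoocta-2,6-dien-1-yl acetate | CC(=O)OC/C=C(\C)CC/C=C(\C)C=O
F4 | step 2 | (2E,6E)-8-acetoxy-2,6-dimethylocta-2,6-dienoic acid | CC(=O)OC/C=C(\C)CC/C=C(\C)C(=O)O
F5 | step 2 | (2S,6E)-8-acetoxy-2,6-dimethyloct-6-enoic acid | CC(=O)OC/C=C(\C)CCC[C@H](C)C(=O)O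
F6 | step 2 | (2S,6E)-8-acetoxy-2,6-dimethyloct-6-enoic isobutyl carbonic anhydride | CC(=O)OC/C=C(\C)CCC[C@H](C)C(=O)OC(=O)OCC(C)C
F7 | step 6 | (4RS,5E,10S)-11-[(tert-butyldimethylsilyl)oxy]-6,10-dimethylundec-5-en-1-yn-4-ol (C4 epimer mixture) | OC(/C=C(\C)CCC[C@H](C)CO[Si](C)(C)C(C)(C)C)CC#C
F8 | step 6 | (4R,5E,10S)-11-[(tert-butyldimethylsilyl)oxy]-6,10-dimethylundec-5-en-1-yn-4-yl acetate | CC(=O)O[C@@H](/C=C(\C)CCC[C@H](C)CO[Si](C)(C)C(C)(C)C)CC#C
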